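**Retrosynthetic overview**

1. The strategy rests on the bond between Cα (the carbon between the lactam C1=O and the quaternary carbon Cq that carries C21H2–O) and C2′ of the tetrasubstituted cyclopentene alkene C1′=C2′. This bond lies in the seven-membered ring Cα–Cq–C4(H)–CH2–CH2–C1′=C2′ that bridges Cα to the bridgehead C4–H. It is cut to a lactam enolate and a C2′ alkenyl bromide. (Other labels: C5 = NCH2 next to C4; C6–C10 = bridge Cq–CH2–CH2–C8H(O)–C9H(CH3)–C10H2–N; C3′ = ring-fusion CH.)
2. After the key step, the cyclopentane Cα–CH2–CH(CO2Me)–C3′–C2′ is closed by ring-closing metathesis between the Cα vinyl group and an α-methylene ester grown from the two-carbon arm on C3′; hydrogenation sets CH(CO2Me).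
3. Before it, the bridged bicyclo[5.2.2] lactam (bridgeheads N and Cq) is cut at N–C1 (transannular aminolysis of a spiro-γ-lactone by a nine-membered cyclic amine) and at N–C10 (Fukuyama–Mitsunobu closure of that amine).
4. The open chain comes from a pyrrolidinone template. An enamine-catalysed aldehyde–nitroalkene Michael addition joins the east chain (Evans aldol) to the west bromocyclopentene (Stork–Danheiser, Horner–Wadsworth–Emmons, asymmetric CuH reduction) and sets C4; lactam-enolate alkylation anti to the C4 chain sets Cq; borohydride opens the template.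
5. Ring order: cyclopentene (from the start) → pyrrolidinone (temporary) → γ-lactone (temporary) → nine-membered amine → six-membered lactam → seven-membered ring (key step) → cyclopentane.

Key step: step 26

Remark: the (R) antipode of DTBM-SEGPHOS in step 4 is an assumption about the sense of induction, to be confirmed on the first run; the Cα configuration of the sulfoxide adduct and of the key-step precursor is left open because both epimers give the same enolate; abbreviations in names: Bn = benzyl, TBS = tert-butyldimethylsilyl, Boc = tert-butoxycarbonyl, Ns = 2-nitrobenzenesulfonyl, Nap = naphthalen-2-ylmethyl, BCP = (3R)-2-bromo-3-[2-(NapO)ethyl]cyclopent-1-en-1-yl, EC = (3R,4R)-3-(benzyloxy)-4-methyl-5-(TBS-oxy)pentyl.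

**West fragment**

Step 1
Reactants: 1 3-ethoxycyclopent-2-en-1-one
Product: 2 2-bromo-3-ethoxycyclopent-2-en-1-one
Conditions: NBS, CH2Cl2, 0 °C → rt
Reagents that add atoms: N-bromosuccinimide, O=C1CCC(=O)N1Br
Why: Electrophilic bromination of the vinylogous ester at its nucleophilic α-carbon should give the 2-bromo enol ether without touching the saturated positions.

Step 2
Reactants: 2 2-bromo-3-ethoxycyclopent-2-en-1-one; 3 [2-(1,3-dioxolan-2-yl)ethyl]magnesium bromide
Product: 5 2-bromo-3-[2-(1,3-dioxolan-2-yl)ethyl]cyclopent-2-en-1-one, via tertiary allylic alcohol 4 (not isolated)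
Conditions: 3 (0.5 M in THF), THF, −78 → 0 °C; then 1 M HCl, 0 °C, 10 min
Reagents that add atoms: none
Why: Stork–Danheiser transposition, in which 1,2-addition of the Grignard reagent to the vinylogous ester carbonyl is followed by acid-promoted loss of ethanol from the tertiary allylic alcohol, should give the 3-alkyl-2-bromoenone while the dioxolane survives the short cold acid contact.

Step 3
Reactants: 5 2-bromo-3-[2-(1,3-dioxolan-2-yl)ethyl]cyclopent-2-en-1-one
Product: 6 methyl (2E)-2-{2-bromo-3-[2-(1,3-dioxolan-2-yl)ethyl]cyclopent-2-en-1-ylidene}acetate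
Conditions: (MeO)2P(O)CH2CO2Me, NaH, THF, 0 → 65 °C
Reagents that add atoms: trimethyl phosphonoacetate, COC(=O)CP(=O)(OC)OC
Why: Horner–Wadsworth–Emmons olefination of the ketone should give the exocyclic dienoate with the ester on the ring-CH2 side (E), because the other geometry suffers allylic strain against the C–Br bond, and any minor Z isomer is removed by chromatography.

Step 4
Reactants: 6 methyl (2E)-2-{2-bromo-3-[2-(1,3-dioxolan-2-yl)ethyl]cyclopent-2-en-1-ylidene}acetate
Product: 7 methyl 2-{(1R)-2-bromo-3-[2-(1,3-dioxolan-2-yl)ethyl]cyclopent-2-en-1-yl}acetate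
Conditions: Cu(OAc)2·H2O (3 mol%), (R)-DTBM-SEGPHOS (3 mol%), (EtO)2MeSiH, t-BuOH, toluene, 0 °C → rt
Reagents that add atoms: none
Why: Asymmetric copper hydride 1,4-reduction of a β,β-disubstituted enoate, in which the ligand-bound CuH adds hydride to one face of C3′ whose two β-substituents (bromoalkenyl and CH2) are well differentiated, should set the (R) centre, with 1,6-reduction disfavoured at the fully substituted C1′ and the alkenyl bromide inert to CuH.

Step 5
Reactants: 7 methyl 2-{(1R)-2-bromo-3-[2-(1,3-dioxolan-2-yl)ethyl]cyclopent-2-en-1-yl}acetate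
Product: 8 2-{(1R)-2-bromo-3-[2-(1,3-dioxolan-2-yl)ethyl]cyclopent-2-en-1-yl}ethan-1-ol
Conditions: i-Bu2AlH, CH2Cl2, −78 → 0 °C; aq. potassium sodium tartrate
Reagents that add atoms: none
Why: Ester reduction with i-Bu2AlH at low temperature should give the primary alcohol without touching the alkenyl bromide or the acetal.

Step 6
Reactants: 8 2-{(1R)-2-bromo-3-[2-(1,3-dioxolan-2-yl)ethyl]cyclopent-2-en-1-yl}ethan-1-ol
Product: 9 2-(2-BCP-ethyl)-1,3-dioxolane
Conditions: NaH, 2-(bromomethyl)naphthalene, Bu4NI (cat.), THF/DMF, 0 °C → rt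
Reagents that add atoms: 2-(bromomethyl)naphthalene, BrCc1ccc2ccccc2c1
Why: Williamson etherification of the primary alkoxide should install the naphthylmethyl ether, a spectator stable to acid, base and hydride and removable later with DDQ in the presence of a benzyl ether.

Step 7
Reactants: 9 2-(2-BCP-ethyl)-1,3-dioxolane
Product: 10 3-BCP-propanal
Conditions: pyridinium p-toluenesulfonate (cat.), acetone/H2O (4:1), 60 °C
Reagents that add atoms: water, O
Why: Acid-catalysed acetal hydrolysis should free the aldehyde, the ether and the alkenyl bromide being inert.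

Step 8
Reactants: 10 3-BCP-propanal
Product: 13 (1E)-1-nitro-4-BCP-but-1-ene, via nitro alcohol 11 (not isolated), via nitro mesylate 12 (not isolated)
Conditions: MeNO2, 1,1,3,3-tetramethylguanidine (10 mol%), THF, 0 °C; then MsCl, i-Pr2NEt, CH2Cl2, −20 → 0 °C
Reagents that add atoms: nitromethane, C[N+](=O)[O-]
Why: Henry addition of nitromethane followed by mesylation and E1cB elimination of the nitro alcohol should give the conjugated (E)-nitroalkene, the thermodynamically preferred geometry.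

**East chain**

Step 9
Reactants: 14 (4S)-4-benzyl-3-propanoyl-1,3-oxazolidin-2-one; 15 hex-5-enal
Product: 16 (4S)-4-benzyl-3-[(2S,3R)-3-hydroxy-2-methyloct-7-enoyl]-1,3-oxazolidin-2-one
Conditions: Bu2BOTf, i-Pr2NEt, CH2Cl2, −78 → 0 °C; 15, −78 → 0 °C; H2O2, MeOH, pH 7 buffer
Reagents that add atoms: none
Why: Evans syn aldol reaction through the Z boron enolate and a chair Zimmerman–Traxler transition state, with the (S)-benzyl auxiliary shielding one enolate face, should set C8 and C9 with the syn relation of OH and CH3.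

Step 10
Reactants: 16 (4S)-4-benzyl-3-[(2S,3R)-3-hydroxy-2-methyloct-7-enoyl]-1,3-oxazolidin-2-one
Product: 17 (2R,3R)-2-methyloct-7-ene-1,3-diol
Conditions: LiBH4, MeOH (1 equiv), THF, 0 °C
Reagents that add atoms: none
Why: Reductive cleavage of the imide with LiBH4 should release the primary alcohol and the recoverable auxiliary without epimerising C9.

Step 11
Reactants: 17 (2R,3R)-2-methyloct-7-ene-1,3-diol
Product: 18 (2R,3R)-2-methyl-1-(TBS-oxy)oct-7-en-3-ol
Conditions: TBSCl (1.05 equiv), imidazole, CH2Cl2, 0 °C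
Reagents that add atoms: tert-butyldimethylsilyl chloride, CC(C)(C)[Si](C)(C)Cl
Why: Silylation with a bulky silyl chloride is selective for the primary alcohol of the 1,3-diol.

Step 12
Reactants: 18 (2R,3R)-2-methyl-1-(TBS-oxy)oct-7-en-3-ol
Product: 19 (2R,3R)-3-(benzyloxy)-2-methyl-1-(TBS-oxy)oct-7-ene
Conditions: BnOC(=NH)CCl3, TfOH (5 mol%), CH2Cl2/cyclohexane, 0 °C
Reagents that add atoms: benzyl 2,2,2-trichloroacetimidate, ClC(Cl)(Cl)C(=N)OCc1ccccc1
Why: Acid-catalysed O-benzylation with the trichloroacetimidate avoids the base that would let the silyl group migrate between the two oxygens.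

Step 13
Reactants: 19 (2R,3R)-3-(benzyloxy)-2-methyl-1-(TBS-oxy)oct-7-ene
Product: 20 (5R,6R)-5-(benzyloxy)-6-methyl-7-(TBS-oxy)heptanal
Conditions: O3, CH2Cl2, −78 °C; then PPh3, −78 °C → rt
Reagents that add atoms: ozone, [O-][O+]=O
Why: Ozonolysis of the terminal alkene with reductive work-up should give the aldehyde one carbon shorter, the benzyl ether surviving at −78 °C when ozone is not used in excess.

**Union and bridged lactam**

Step 14
Reactants: 20 (5R,6R)-5-(benzyloxy)-6-methyl-7-(TBS-oxy)heptanal; 13 (1E)-1-nitro-4-BCP-but-1-ene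
Product: 21 (2S,3S)-2-EC-3-(nitromethyl)-5-BCP-pentanal
Conditions: (R)-α,α-diphenylprolinol trimethylsilyl ether (10 mol%), 4-nitrophenol (10 mol%), toluene, 0 °C → rt
Reagents that add atoms: none
Why: Enamine-catalysed Michael addition of an aldehyde to a nitroalkene, in which the (R)-diarylprolinol silyl ether forms the E enamine and shields one face so that the nitroalkene is attacked through an acyclic synclinal transition state, should set C4 as (S) and give the syn adduct, whose centre α to the aldehyde is erased later by enolisation.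

Step 15
Reactants: 21 (2S,3S)-2-EC-3-(nitromethyl)-5-BCP-pentanal
Product: 23 methyl (2S,3S)-2-EC-3-(nitromethyl)-5-BCP-pentanoate, via nitro acid 22 (not isolated)
Conditions: NaClO2, NaH2PO4, 2-methylbut-2-ene, t-BuOH/H2O, 0 °C → rt; then Me3SiCHN2, toluene/MeOH, 0 °C
Reagents that add atoms: sodium chlorite NaClO2, [Na+].[O-]Cl=O; trimethylsilyldiazomethane, C[Si](C)(C)C=[N+]=[N-]
Why: Pinnick oxidation of the aldehyde with a hypochlorite scavenger and methylation of the acid with Me3SiCHN2 should give the γ-nitro ester without loss of the silyl or ether groups.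

Step 16
Reactants: 23 methyl (2S,3S)-2-EC-3-(nitromethyl)-5-BCP-pentanoate
Product: 25 (3S,4S)-3-EC-4-(2-BCP-ethyl)pyrrolidin-2-one, via amino ester 24 (not isolated)
Conditions: Zn dust, AcOH, THF, 0 °C → rt; then aq. NaHCO3; MeOH, 50 °C
Reagents that add atoms: none
Why: Dissolving-metal reduction of the nitro group with zinc in acetic acid spares the alkenyl bromide, and the γ-amino ester should close to the five-membered lactam on neutralisation and mild heating.

Step 17
Reactants: 25 (3S,4S)-3-EC-4-(2-BCP-ethyl)pyrrolidin-2-one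
Product: 26 tert-butyl (3S,4S)-3-EC-4-(2-BCP-ethyl)-2-oxopyrrolidine-1-carboxylate
Conditions: Boc2O, Et3N, 4-(dimethylamino)pyridine (cat.), CH2Cl2, rt
Reagents that add atoms: di-tert-butyl dicarbonate, CC(C)(C)OC(=O)OC(=O)OC(C)(C)C
Why: Catalysed N-acylation with Boc2O makes the lactam carbonyl imide-like, which acidifies C-3 for the alkylation and activates the ring for later reductive opening.

Step 18
Reactants: 26 tert-butyl (3S,4S)-3-EC-4-(2-BCP-ethyl)-2-oxopyrrolidine-1-carboxylate
Product: 27 tert-butyl (3S,4S)-3-EC-3-(2-methoxy-2-oxoethyl)-4-(2-BCP-ethyl)-2-oxopyrrolidine-1-carboxylate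
Conditions: LiN(SiMe3)2, THF, −78 °C; BrCH2CO2Me, −78 → −40 °C
Reagents that add atoms: methyl bromoacetate, COC(=O)CBr
Why: Alkylation of the lithium enolate of the N-Boc lactam with the reactive bromoacetate should occur on the face anti to the neighbouring C4 side chain (1,2-induction in the five-membered ring), placing CH2CO2Me trans and the C6 chain cis to the C4 chain and so setting the quaternary Cq.

Step 19
Reactants: 27 tert-butyl (3S,4S)-3-EC-3-(2-methoxy-2-oxoethyl)-4-(2-BCP-ethyl)-2-oxopyrrolidine-1-carboxylate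
Product: 29 tert-butyl N-{(2S)-2-[(3S)-3-EC-5-oxooxolan-3-yl]-4-BCP-butyl}carbamate, via hydroxy ester 28 (not isolated)
Conditions: NaBH4, THF/MeOH (4:1), 0 °C → rt; then pyridinium p-toluenesulfonate (cat.), CH2Cl2, rt
Reagents that add atoms: none
Why: Borohydride reduction of the imide-type lactam carbonyl gives a hemiaminal that opens to the aldehyde and is reduced to the C21 alcohol, which should lactonise onto the neighbouring methyl ester (5-exo), so that the template is opened to the Boc-amine while C21 and C1 are locked as a γ-lactone.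

Step 20
Reactants: 29 tert-butyl N-{(2S)-2-[(3S)-3-EC-5-oxooxolan-3-yl]-4-BCP-butyl}carbamate
Product: 30 (2S)-2-{(3S)-3-[(3R,4R)-3-(benzyloxy)-5-hydroxy-4-methylpentyl]-5-oxooxolan-3-yl}-4-BCP-butan-1-aminium chloride
Conditions: HCl (3 M in MeOH), 0 °C → rt; concentrate
Reagents that add atoms: hydrogen chloride, Cl
Why: Acidolysis with methanolic HCl should remove the Boc group and the primary silyl ether in one operation, the γ-lactone and the benzyl and naphthylmethyl ethers being stable to it.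

Step 21
Reactants: 30 (2S)-2-{(3S)-3-[(3R,4R)-3-(benzyloxy)-5-hydroxy-4-methylpentyl]-5-oxooxolan-3-yl}-4-BCP-butan-1-aminium chloride
Product: 31 N-{(2S)-2-[(3S)-3-[(3R,4R)-3-(benzyloxy)-5-hydroxy-4-methylpentyl]-5-oxooxolan-3-yl]-4-BCP-butyl}-2-nitrobenzenesulfonamide
Conditions: 2-nitrobenzenesulfonyl chloride, sat. aq. NaHCO3/CH2Cl2, 0 °C
Reagents that add atoms: 2-nitrobenzenesulfonyl chloride, O=S(=O)(Cl)c1ccccc1[N+](=O)[O-]
Why: Schotten–Baumann sulfonylation should trap the primary amine as it is released from its salt, faster than it can attack the γ-lactone, and leaves the C10 alcohol untouched.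

Step 22
Reactants: 31 N-{(2S)-2-[(3S)-3-[(3R,4R)-3-(benzyloxy)-5-hydroxy-4-methylpentyl]-5-oxooxolan-3-yl]-4-BCP-butyl}-2-nitrobenzenesulfonamide
Product: 32 N-Ns nine-membered amine spiro-fused at Cq to the γ-lactone
Conditions: PPh3, DIAD, toluene/THF (0.005 M, slow addition of 31), 0 °C → rt
Reagents that add atoms: none
Why: Fukuyama–Mitsunobu cyclisation, in which the acidic Ns-amide N–H is alkylated by the phosphonium-activated primary C10 alcohol (SN2 at a CH2, no stereocentre involved), should close the nine-membered amine under high dilution, helped by the quaternary Cq in the chain.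

Step 23
Reactants: 32 N-Ns nine-membered amine spiro-fused at Cq to the γ-lactone
Product: 34 bridged lactam alcohol (Cq–CH2OH; Cα = CH2), via free nine-membered amine 33 (not isolated)
Conditions: PhSH, K2CO3, MeCN, rt; then 2-hydroxypyridine (20 mol%), toluene, 90 °C
Reagents that add atoms: none
Why: Thiolate ipso-substitution on the nitroarene (Meisenheimer adduct, loss of SO2) frees the ring amine, which should open the spiro-lactone at C1 through a six-membered transition state (transannular aminolysis), closing the bridged six-membered lactam and releasing the C21 alcohol.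

Step 24
Reactants: 34 bridged lactam alcohol (Cq–CH2OH; Cα = CH2)
Product: 35 bridged lactam TBS ether (Cq–CH2OTBS; Cα = CH2)
Conditions: TBSOTf, 2,6-lutidine, CH2Cl2, 0 °C
Reagents that add atoms: tert-butyldimethylsilyl trifluoromethanesulfonate, CC(C)(C)[Si](C)(C)OS(=O)(=O)C(F)(F)F
Why: Silylation of the neopentyl primary alcohol with the silyl triflate should protect C21–OH for the strong-base steps that follow.

Step 25
Reactants: 35 bridged lactam TBS ether (Cq–CH2OTBS; Cα = CH2)
Product: 37 α-vinyl bridged lactam (key-step precursor; Cα epimers), via sulfoxide adduct 36 (not isolated)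
Conditions: LiN(i-Pr)2, THF, −78 °C; CH2=CHS(O)Ph, −78 → −30 °C; AcOH; then NaHCO3 (solid), toluene, 110 °C
Reagents that add atoms: phenyl vinyl sulfoxide, C=CS(=O)c1ccccc1
Why: Michael addition of the lithium lactam enolate (the only acidic C–H in the molecule) to the vinyl sulfoxide followed by thermal syn-elimination of benzenesulfenic acid is a two-stage enolate vinylation that can only place the double bond in the terminal position, either Cα epimer being acceptable.

Step 26
Reactants: 37 α-vinyl bridged lactam (key-step precursor; Cα epimers)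
Product: 38 tetracycle with the C2′–Cα bond, quaternary Cα (R) bearing vinyl, and the new seven-membered ring
Conditions: KN(SiMe3)2 (1.3 equiv), toluene, −78 → 0 °C; then Pd[P(t-Bu)3]2 (10 mol%), 70 °C
Reagents that add atoms: none
Why: Oxidative addition of zerovalent palladium into the C2′–Br bond, binding of the potassium dienolate (from deprotonation of the doubly activated Cα–H) as a C-bound palladium enolate and reductive elimination form the C2′–Cα bond. The closest known reaction type is the palladium-catalysed intramolecular α-alkenylation of ketone and amide enolates with alkenyl halides used to build bridged rings. The seven-membered ring Cα–Cq–C4–CH2–CH2–C1′=C2′ closes in a 7-exo sense at the enolate α-carbon. The new quaternary centre Cα is controlled by the tether: the chain on C4 lies on the lactam face anti to the C6–C10 bridge, so only that enolate face can reach palladium and the vinyl group ends syn to the bridge. The step needs α- over γ-coupling of the dienolate and a single enolate; the first is secured because γ-attack would need a nine-membered ring, the second because the arm on C3′ is carried as an ether (an ester there would give a second enolate next to the lactam carbonyl) and no other acidic C–H is present. β-Hydride elimination is impossible once Cα is quaternary.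

**After the key step**

Step 27
Reactants: 38 tetracycle with the C2′–Cα bond, quaternary Cα (R) bearing vinyl, and the new seven-membered ring
Product: 39 tetracyclic primary alcohol (arm = CH2CH2OH)
Conditions: DDQ, CH2Cl2/pH 7 buffer (10:1), 0 °C → rt
Reagents that add atoms: none
Why: Oxidative cleavage of the electron-rich naphthylmethyl ether by DDQ (hydride abstraction, then hydrolysis of the oxocarbenium ion) should free the primary alcohol while the benzyl and silyl ethers remain.

Step 28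
Reactants: 39 tetracyclic primary alcohol (arm = CH2CH2OH)
Product: 41 tetracyclic methyl ester (arm = CH2CO2Me), via carboxylic acid 40 (not isolated)
Conditions: TEMPO (20 mol%), PhI(OAc)2, MeCN/H2O (1:1), rt; then Me3SiCHN2, toluene/MeOH, 0 °C
Reagents that add atoms: water, O; trimethylsilyldiazomethane, C[Si](C)(C)C=[N+]=[N-]
Why: Nitroxyl-catalysed oxidation takes the primary alcohol through the aldehyde hydrate to the acid without touching the alkenes, and Me3SiCHN2 then gives the methyl ester.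

Step 29
Reactants: 41 tetracyclic methyl ester (arm = CH2CO2Me)
Product: 44 tetracyclic acrylate (arm = C(=CH2)CO2Me), via Mannich base 42 (not isolated), via ammonium iodide 43 (not isolated)
Conditions: LiN(i-Pr)2, THF, −78 °C; (CH2=NMe2)I, −78 → 0 °C; then MeI, MeOH, rt; then sat. aq. NaHCO3, CH2Cl2, rt
Reagents that add atoms: N,N-dimethylmethyleneiminium iodide (Eschenmoser's salt), C=[N+](C)C.[I-]
Why: Ester α-methylenation by Mannich reaction of the lithium ester enolate (the lactam has no α-hydrogen left) with the iminium salt, N-methylation and E1cB elimination of trimethylamine should give the acrylate, the enolate being kept at −78 °C so that it does not attack the nearby lactam carbonyl.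

Step 30
Reactants: 44 tetracyclic acrylate (arm = C(=CH2)CO2Me)
Product: 45 pentacyclic cyclopentene ester (Cα–CH=C(CO2Me)–C3′)
Conditions: second-generation Grubbs catalyst (10 mol%), toluene (0.005 M), 80 °C, Ar sparge
Reagents that add atoms: none
Why: Ring-closing metathesis between the vinyl group on Cα and the acrylate alkene should close the five-membered ring with loss of ethene, five-ring formation and the conjugated product driving a reaction between two hindered alkenes.

Step 31
Reactants: 45 pentacyclic cyclopentene ester (Cα–CH=C(CO2Me)–C3′)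
Product: 46 pentacyclic primary alcohol (Cq–CH2OH)
Conditions: HF·pyridine, pyridine, THF, 0 °C → rt
Reagents that add atoms: none
Why: Fluoride cleavage of the primary silyl ether with buffered HF·pyridine should free C21–OH without touching the esters or the benzyl ether.

Step 32
Reactants: 46 pentacyclic primary alcohol (Cq–CH2OH)
Product: 47 pentacyclic acetate (Cq–CH2OAc; C8–OBn)
Conditions: Ac2O, pyridine, 4-(dimethylamino)pyridine (cat.), CH2Cl2, rt
Reagents that add atoms: acetic anhydride, CC(=O)OC(C)=O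
Why: Catalysed acylation of the only free hydroxyl group should give the primary acetate.

Step 33
Reactants: 47 pentacyclic acetate (Cq–CH2OAc; C8–OBn)
Product: 48 CNP0296366.1
Conditions: H2 (1 atm), 10% Pd/C, EtOAc/MeOH, rt
Reagents that add atoms: none
Why: Heterogeneous hydrogenation should add hydrogen to the conjugated trisubstituted alkene from the convex face of the bicyclo[3.3.0] unit (the face of the C3′ hydrogen, anti to the bulky Cq), which sets CH(CO2Me) as (R) with its hydrogen cis to the C3′ hydrogen, while the benzyl ether is hydrogenolysed and the shielded tetrasubstituted alkene is left.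

**Compound list**

1 | 3-ethoxycyclopent-2-en-1-one | CCOC1=CC(=O)CC1 | starting material
2 | 2-bromo-3-ethoxycyclopent-2-en-1-one | CCOC1=C(Br)C(=O)CC1 | intermediate
3 | [2-(1,3-dioxolan-2-yl)ethyl]magnesium bromide (0.5 M in THF) | Br[Mg]CCC1OCCO1 | starting material
4 | 2-bromo-1-[2-(1,3-dioxolan-2-yl)ethyl]-3-ethoxycyclopent-2-en-1-ol (racemic; not isolated) | CCOC1=C(Br)C(O)(CCC2OCCO2)CC1 | intermediate
5 | 2-bromo-3-[2-(1,3-dioxolan-2-yl)ethyl]cyclopent-2-en-1-one | O=C1CCC(CCC2OCCO2)=C1Br | intermediate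
6 | methyl (2E)-2-{2-bromo-3-[2-(1,3-dioxolan-2-yl)ethyl]cyclopent-2-en-1-ylidene}acetate | COC(=O)/C=C1\CCC(CCC2OCCO2)=C1Br | intermediate
7 | methyl 2-{(1R)-2-bromo-3-[2-(1,3-dioxolan-2-yl)ethyl]cyclopent-2-en-1-yl}acetate | O1CCOC1CCC1=C(Br)[C@@H](CC(=O)OC)CC1 | intermediate
8 | 2-{(1R)-2-bromo-3-[2-(1,3-dioxolan-2-yl)ethyl]cyclopent-2-en-1-yl}ethan-1-ol | O1CCOC1CCC1=C(Br)[C@@H](CCO)CC1 | intermediate
9 | 2-{2-[(3R)-2-bromo-3-[2-(naphthalen-2-ylmethoxy)ethyl]cyclopent-1-en-1-yl]ethyl}-1,3-dioxolane | O1CCOC1CCC1=C(Br)[C@@H](CCOCc2ccc3ccccc3c2)CC1 | intermediate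
10 | 3-{(3R)-2-bromo-3-[2-(naphthalen-2-ylmethoxy)ethyl]cyclopent-1-en-1-yl}propanal | O=CCCC1=C(Br)[C@@H](CCOCc2ccc3ccccc3c2)CC1 | intermediate
11 | 4-{(3R)-2-bromo-3-[2-(naphthalen-2-ylmethoxy)ethyl]cyclopent-1-en-1-yl}-1-nitrobutan-2-ol (carbinol epimers; not isolated) | [O-][N+](=O)CC(O)CCC1=C(Br)[C@@H](CCOCc2ccc3ccccc3c2)CC1 | intermediate
12 | methanesulfonate of 11 (not isolated) | [O-][N+](=O)CC(OS(C)(=O)=O)CCC1=C(Br)[C@@H](CCOCc2ccc3ccccc3c2)CC1 | intermediate
13 | 2-({2-[(1R)-2-bromo-3-[(3E)-4-nitrobut-3-en-1-yl]cyclopent-2-en-1-yl]ethoxy}methyl)naphthalene | [O-][N+](=O)/C=C/CCC1=C(Br)[C@@H](CCOCc2ccc3ccccc3c2)CC1 | intermediate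
14 | (4S)-4-benzyl-3-propanoyl-1,3-oxazolidin-2-one | CCC(=O)N1[C@@H](Cc2ccccc2)COC1=O | starting material
15 | hex-5-enal | C=CCCCC=O | starting material
16 | (4S)-4-benzyl-3-[(2S,3R)-3-hydroxy-2-methyloct-7-enoyl]-1,3-oxazolidin-2-one | C=CCCC[C@@H](O)[C@H](C)C(=O)N1[C@@H](Cc2ccccc2)COC1=O | intermediate
17 | (2R,3R)-2-methyloct-7-ene-1,3-diol | C=CCCC[C@@H](O)[C@H](C)CO | intermediate
18 | (2R,3R)-1-[(tert-butyldimethylsilyl)oxy]-2-methyloct-7-en-3-ol | C=CCCC[C@@H](O)[C@H](C)CO[Si](C)(C)C(C)(C)C | intermediate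
19 | {[(2R,3R)-3-(benzyloxy)-2-methyloct-7-en-1-yl]oxy}(tert-butyl)dimethylsilane | C=CCCC[C@@H](OCc1ccccc1)[C@H](C)CO[Si](C)(C)C(C)(C)C | intermediate
20 | (5R,6R)-5-(benzyloxy)-7-[(tert-butyldimethylsilyl)oxy]-6-methylheptanal | O=CCCC[C@@H](OCc1ccccc1)[C@H](C)CO[Si](C)(C)C(C)(C)C | intermediate
21 | (2S,3S)-2-EC-3-(nitromethyl)-5-BCP-pentanal (syn Michael adduct) | O=C[C@@H](CC[C@@H](OCc1ccccc1)[C@H](C)CO[Si](C)(C)C(C)(C)C)[C@H](CCC1=C(Br)[C@@H](CCOCc2ccc3ccccc3c2)CC1)C[N+](=O)[O-] | intermediate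
22 | (2S,3S)-2-EC-3-(nitromethyl)-5-BCP-pentanoic acid (not isolated) | OC(=O)[C@@H](CC[C@@H](OCc1ccccc1)[C@H](C)CO[Si](C)(C)C(C)(C)C)[C@H](CCC1=C(Br)[C@@H](CCOCc2ccc3ccccc3c2)CC1)C[N+](=O)[O-] | intermediate
23 | methyl (2S,3S)-2-EC-3-(nitromethyl)-5-BCP-pentanoate | COC(=O)[C@@H](CC[C@@H](OCc1ccccc1)[C@H](C)CO[Si](C)(C)C(C)(C)C)[C@H](CCC1=C(Br)[C@@H](CCOCc2ccc3ccccc3c2)CC1)C[N+](=O)[O-] | intermediate
24 | methyl (2S,3S)-3-(aminomethyl)-2-EC-5-BCP-pentanoate (not isolated) | COC(=O)[C@@H](CC[C@@H](OCc1ccccc1)[C@H](C)CO[Si](C)(C)C(C)(C)C)[C@H](CCC1=C(Br)[C@@H](CCOCc2ccc3ccccc3c2)CC1)CN | intermediate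
25 | (3S,4S)-3-EC-4-(2-BCP-ethyl)pyrrolidin-2-one (3,4-trans) | O=C1NC[C@@H](CCC2=C(Br)[C@@H](CCOCc3ccc4ccccc4c3)CC2)[C@@H]1CC[C@@H](OCc1ccccc1)[C@H](C)CO[Si](C)(C)C(C)(C)C | intermediate
26 | tert-butyl (3S,4S)-3-EC-4-(2-BCP-ethyl)-2-oxopyrrolidine-1-carboxylate | O=C1N(C(=O)OC(C)(C)C)C[C@@H](CCC2=C(Br)[C@@H](CCOCc3ccc4ccccc4c3)CC2)[C@@H]1CC[C@@H](OCc1ccccc1)[C@H](C)CO[Si](C)(C)C(C)(C)C | intermediate
27 | tert-butyl (3S,4S)-3-EC-3-(2-methoxy-2-oxoethyl)-4-(2-BCP-ethyl)-2-oxopyrrolidine-1-carboxylate (CH2CO2Me trans to the C-4 chain) | O=C1N(C(=O)OC(C)(C)C)C[C@@H](CCC2=C(Br)[C@@H](CCOCc3ccc4ccccc4c3)CC2)[C@@]1(CC(=O)OC)CC[C@@H](OCc1ccccc1)[C@H](C)CO[Si](C)(C)C(C)(C)C | intermediate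
28 | methyl (3S,4S)-4-{[(tert-butoxycarbonyl)amino]methyl}-3-EC-3-(hydroxymethyl)-6-BCP-hexanoate (not isolated) | COC(=O)C[C@@](CO)(CC[C@@H](OCc1ccccc1)[C@H](C)CO[Si](C)(C)C(C)(C)C)[C@@H](CNC(=O)OC(C)(C)C)CCC1=C(Br)[C@@H](CCOCc2ccc3ccccc3c2)CC1 | intermediate
29 | tert-butyl N-{(2S)-2-[(3S)-3-EC-5-oxooxolan-3-yl]-4-BCP-butyl}carbamate | O=C1OC[C@](C1)(CC[C@@H](OCc1ccccc1)[C@H](C)CO[Si](C)(C)C(C)(C)C)[C@@H](CNC(=O)OC(C)(C)C)CCC1=C(Br)[C@@H](CCOCc2ccc3ccccc3c2)CC1 | intermediate
30 | (2S)-2-{(3S)-3-[(3R,4R)-3-(benzyloxy)-5-hydroxy-4-methylpentyl]-5-oxooxolan-3-yl}-4-BCP-butan-1-aminium chloride | O=C1OC[C@](C1)(CC[C@@H](OCc1ccccc1)[C@H](C)CO)[C@@H](C[NH3+])CCC1=C(Br)[C@@H](CCOCc2ccc3ccccc3c2)CC1.[Cl-] | intermediate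
31 | N-{(2S)-2-[(3S)-3-[(3R,4R)-3-(benzyloxy)-5-hydroxy-4-methylpentyl]-5-oxooxolan-3-yl]-4-BCP-butyl}-2-nitrobenzenesulfonamide | O=C1OC[C@](C1)(CC[C@@H](OCc1ccccc1)[C@H](C)CO)[C@@H](CNS(=O)(=O)c1ccccc1[N+](=O)[O-])CCC1=C(Br)[C@@H](CCOCc2ccc3ccccc3c2)CC1 | intermediate
32 | N-Ns nine-membered amine, ring N(Ns)–C5H2–C4H(CH2CH2-BCP)–Cq–C6H2–C7H2–C8H(OBn)–C9H(CH3)–C10H2, spiro at Cq to the γ-lactone O–C21H2–Cq–CαH2–C1(=O); Cq S, C4 S, C8 R, C9 R | O=C1OC[C@]2(C1)CC[C@@H](OCc1ccccc1)[C@H](C)CN(S(=O)(=O)c1ccccc1[N+](=O)[O-])C[C@H]2CCC1=C(Br)[C@@H](CCOCc3ccc4ccccc4c3)CC1 | intermediate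
33 | 32 with N–H in place of N–Ns (not isolated) | O=C1OC[C@]2(C1)CC[C@@H](OCc1ccccc1)[C@H](C)CNC[C@H]2CCC1=C(Br)[C@@H](CCOCc3ccc4ccccc4c3)CC1 | intermediate
34 | bridged lactam alcohol: six-membered lactam N–C1(=O)–CαH2–Cq–C4H–C5H2 with N and Cq joined by C10H2–C9H(CH3)–C8H(OBn)–C7H2–C6H2; Cq–CH2OH; C4–CH2CH2-BCP; Cq S, C4 S, C8 R, C9 R | C1C(=O)N2C[C@@H](CCC3=C(Br)[C@@H](CCOCc4ccc5ccccc5c4)CC3)[C@]1(CO)CC[C@@H](OCc1ccccc1)[C@H](C)C2 | intermediate
35 | TBS ether of 34 (Cq–CH2OTBS) | C1C(=O)N2C[C@@H](CCC3=C(Br)[C@@H](CCOCc4ccc5ccccc5c4)CC3)[C@]1(CO[Si](C)(C)C(C)(C)C)CC[C@@H](OCc1ccccc1)[C@H](C)C2 | intermediate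
36 | 35 carrying CH2CH2S(O)Ph on Cα (epimers at Cα and S; Cq now R by CIP rules, same spatial arrangement; not isolated) | O=S(CCC1C(=O)N2C[C@@H](CCC3=C(Br)[C@@H](CCOCc4ccc5ccccc5c4)CC3)[C@]1(CO[Si](C)(C)C(C)(C)C)CC[C@@H](OCc1ccccc1)[C@H](C)C2)c1ccccc1 | intermediate
37 | key-step precursor: 35 carrying CH=CH2 on Cα (Cα epimers; Cq R by CIP rules, C4 S, C8 R, C9 R, C3′ R) | C=CC1C(=O)N2C[C@@H](CCC3=C(Br)[C@@H](CCOCc4ccc5ccccc5c4)CC3)[C@]1(CO[Si](C)(C)C(C)(C)C)CC[C@@H](OCc1ccccc1)[C@H](C)C2 | intermediate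
38 | key-step product: C2′ bonded to Cα (seven-membered ring Cα–Cq–C4–CH2–CH2–C1′=C2′); Cα (R) carries vinyl; C3′ (R) carries CH2CH2ONap; Cq–CH2OTBS (Cq R); C4 S; C8–OBn (R); C9 R | C=C[C@@]23C(=O)N4C[C@@H](CCC5=C2[C@@H](CCOCc6ccc7ccccc7c6)CC5)[C@]3(CO[Si](C)(C)C(C)(C)C)CC[C@@H](OCc8ccccc8)[C@H](C)C4 | intermediate
39 | 38 with CH2CH2OH on C3′ | C=C[C@@]23C(=O)N4C[C@@H](CCC5=C2[C@@H](CCO)CC5)[C@]3(CO[Si](C)(C)C(C)(C)C)CC[C@@H](OCc6ccccc6)[C@H](C)C4 | intermediate
40 | 38 with CH2CO2H on C3′ (not isolated) | C=C[C@@]23C(=O)N4C[C@@H](CCC5=C2[C@@H](CC(=O)O)CC5)[C@]3(CO[Si](C)(C)C(C)(C)C)CC[C@@H](OCc6ccccc6)[C@H](C)C4 | intermediate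
41 | 38 with CH2CO2Me on C3′ | C=C[C@@]23C(=O)N4C[C@@H](CCC5=C2[C@@H](CC(=O)OC)CC5)[C@]3(CO[Si](C)(C)C(C)(C)C)CC[C@@H](OCc6ccccc6)[C@H](C)C4 | intermediate
42 | 41 with CH2NMe2 on the ester α-carbon (epimers; not isolated) | C=C[C@@]23C(=O)N4C[C@@H](CCC5=C2[C@@H](C(CN(C)C)C(=O)OC)CC5)[C@]3(CO[Si](C)(C)C(C)(C)C)CC[C@@H](OCc6ccccc6)[C@H](C)C4 | intermediate
43 | trimethylammonium iodide of 42 (not isolated) | C=C[C@@]23C(=O)N4C[C@@H](CCC5=C2[C@@H](C(C[N+](C)(C)C)C(=O)OC)CC5)[C@]3(CO[Si](C)(C)C(C)(C)C)CC[C@@H](OCc6ccccc6)[C@H](C)C4.[I-] | intermediate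
44 | 38 with C(=CH2)CO2Me on C3′ (C3′ S by CIP rules, same spatial arrangement) | C=C[C@@]23C(=O)N4C[C@@H](CCC5=C2[C@@H](C(=C)C(=O)OC)CC5)[C@]3(CO[Si](C)(C)C(C)(C)C)CC[C@@H](OCc6ccccc6)[C@H](C)C4 | intermediate
45 | pentacycle with the cyclopentene Cα–CH=C(CO2Me)–C3′–C2′; Cq–CH2OTBS; C8–OBn | COC(=O)C1=C[C@@]23C(=O)N4C[C@@H](CCC5=C2[C@@H]1CC5)[C@]3(CO[Si](C)(C)C(C)(C)C)CC[C@@H](OCc6ccccc6)[C@H](C)C4 | intermediate
46 | 45 with Cq–CH2OH | COC(=O)C1=C[C@@]23C(=O)N4C[C@@H](CCC5=C2[C@@H]1CC5)[C@]3(CO)CC[C@@H](OCc6ccccc6)[C@H](C)C4 | intermediate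
47 | 45 with Cq–CH2OAc | COC(=O)C1=C[C@@]23C(=O)N4C[C@@H](CCC5=C2[C@@H]1CC5)[C@]3(COC(C)=O)CC[C@@H](OCc6ccccc6)[C@H](C)C4 | intermediate
48 | CNP0296366.1 (CH(CO2Me) R, Cα R, Cq R, C4 S, C3′ R, C8 R, C9 R) | COC(=O)[C@@H]1C[C@@]23C(=O)N4C[C@@H](CCC5=C2[C@@H]1CC5)[C@]3(COC(C)=O)CC[C@@H](O)[C@H](C)C4 | target

**Step count and risks**

Total steps: 33. Longest linear sequence: 28 steps (steps 1–8, then 14–33); the east chain (steps 9–13) is a five-step branch.

Steps most likely to fail:

Step 26 (key step). What may go wrong: reductive elimination at the crowded Cα, which becomes a quaternary carbon next to quaternary Cq, is slow, so protodebromination of the alkenylpalladium species and γ-reprotonation of the dienolate (drift to the conjugated ethylidene lactam) take over. Fallback: make the same C2′–Cα bond by an intramolecular Heck reaction instead of an enolate coupling. It sets out from 35. Aldol addition of its lithium enolate (LiN(i-Pr)2, THF, −78 °C) to acetaldehyde should give the β-hydroxy lactam F1, and mesylation followed by DBU elimination the α-ethylidene lactam F2. With Pd(OAc)2, P(o-tol)3 and Cy2NMe (DMF, 90 °C) the alkenylpalladium bromide should add 7-exo to Cα from the only face the tether allows, and β-hydride elimination from the methyl group should regenerate the vinyl group. The fallback comes back to the route at 38.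

Step 22. What may go wrong: intermolecular alkylation (dimers, oligomers) competes with closure of the strained nine-membered ring. Fallback: invert the order of ring formation. It sets out from 30. Freeing the amine (Et3N, MeOH, 40 °C) should let it open the γ-lactone to the monocyclic six-membered lactam diol F3. The less hindered C10 alcohol (the C21 alcohol is neopentyl) should then be tosylated selectively (TsCl, Et3N, Me3N·HCl cat., 0 °C) to the C10 tosylate F4. Deprotonation of the lactam N–H with KN(SiMe3)2 at high dilution (THF, 0 → 50 °C) should close the nine-membered ring by N-alkylation. The fallback comes back at 34.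

Step 30. What may go wrong: the ruthenium carbene does not load onto either hindered alkene (vinyl on quaternary Cα, 1,1-disubstituted acrylate) and decomposes before ring closure. Fallback: close the five-membered ring by an aldol condensation instead of metathesis. It sets out from 41. Lemieux–Johnson cleavage of the vinyl group (OsO4 cat., NaIO4, 2,6-lutidine, dioxane/H2O; the tetrasubstituted alkene reacts much more slowly) should give the Cα aldehyde F5. Its lithium ester enolate (LiN(SiMe3)2, THF, −78 °C) should add to the aldehyde in a 5-exo aldol reaction to give the β-hydroxy ester F6. Mesylation and DBU elimination should then give the same cyclopentene ester. The fallback comes back at 45.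

Further compounds
F1 | step 26 | β-hydroxy lactam: 35 carrying CH(OH)CH3 on Cα (epimers) | CC(O)C1C(=O)N2C[C@@H](CCC3=C(Br)[C@@H](CCOCc4ccc5ccccc5c4)CC3)[C@]1(CO[Si](C)(C)C(C)(C)C)CC[C@@H](OCc1ccccc1)[C@H](C)C2
F2 | step 26 | α-ethylidene lactam: 35 with Cα=CH–CH3 (E/Z) | CC=C1C(=O)N2C[C@@H](CCC3=C(Br)[C@@H](CCOCc4ccc5ccccc5c4)CC3)[C@]1(CO[Si](C)(C)C(C)(C)C)CC[C@@H](OCc1ccccc1)[C@H](C)C2
F3 | step 22 | monocyclic six-membered lactam diol: NH–C1(=O)–CαH2–Cq(CH2OH)(CH2CH2CH(OBn)CH(CH3)CH2OH)–C4H(CH2CH2-BCP)–C5H2 | O=C1C[C@@](CO)(CC[C@@H](OCc2ccccc2)[C@H](C)CO)[C@H](CCC2=C(Br)[C@@H](CCOCc3ccc4ccccc4c3)CC2)CN1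
F4 | step 22 | C10 p-toluenesulfonate of F3 | O=C1C[C@@](CO)(CC[C@@H](OCc2ccccc2)[C@H](C)COS(=O)(=O)c2ccc(C)cc2)[C@H](CCC2=C(Br)[C@@H](CCOCc3ccc4ccccc4c3)CC2)CN1
F5 | step 30 | Cα aldehyde: 41 with CHO in place of vinyl | O=C[C@@]23C(=O)N4C[C@@H](CCC5=C2[C@@H](CC(=O)OC)CC5)[C@]3(CO[Si](C)(C)C(C)(C)C)CC[C@@H](OCc6ccccc6)[C@H](C)C4
F6 | step 30 | β-hydroxy ester: cyclopentanol Cα–CH(OH)–CH(CO2Me)–C3′ (epimers at both new centres) | COC(=O)C1C(O)[C@@]23C(=O)N4C[C@@H](CCC5=C2[C@@H]1CC5)[C@]3(CO[Si](C)(C)C(C)(C)C)CC[C@@H](OCc6ccccc6)[C@H](C)C4
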